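**Retrosynthetic overview**
- The target is U(4β→6)M(4β→8)L (U and M epicatechin 3-O-gallate, L catechin; flavan numbering). The strategy rests on C4 of unit M, a doubly benzylic carbon between C4a of ring A of M and C8 of ring A of L, and on the cis aryl/galloyloxy pair at C2/C3 of M, which is a (Z)-enol gallate.
- Key disconnection: ring C of M by [4+2] addition of the (Z)-enol gallate to the ortho-quinone methide O1=C8a–C4a=C4, made at the anode from a 2-benzylphenol; this forms O1–C2 and C3–C4.
- The 2-benzylphenol comes from an sp3–sp2 Suzuki coupling of a catechin C8–CH2–boronate with an iodophenol aldehyde. Its formyl group (C6 of M) blocks the position para to the phenol and later becomes C4 of unit U.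
- Ring C of U is closed by a second quinone methide [4+2] addition (aldehyde, 3,5-bis(benzyloxy)phenol and the same enol gallate); hydrogenolysis of nineteen benzyl ethers ends the route.
- Ring order: rings of L from (+)-catechin, then ring C of M (step 10), then ring C of U (step 11).

Key step: step 10

Remark on the chemistry: the group para to the phenol in the key step is carried as a formyl group, not an ester, because it must become C4 of unit U after a gallate ester is in place, when an ester could no longer be reduced selectively. 3,5-Bis(benzyloxy)phenol, 3,4-bis(benzyloxy)benzaldehyde and 3,4,5-tris(benzyloxy)benzoic acid are taken as commercial; Bn = benzyl.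

**Route**

Step 1
Reactants: 1 (+)-catechin
Product: 2 5,7,3',4'-tetra-O-benzyl-(+)-catechin
Conditions: BnBr (4.4 equiv), K2CO3, DMF, 0 °C to rt
Reagents that add atoms: benzyl bromide, BrCc1ccccc1
Why: Williamson ether synthesis in which K2CO3 deprotonates only the four phenols, so the secondary 3-OH stays free and C2 and C3 are untouched.

Step 2
Reactants: 2 5,7,3',4'-tetra-O-benzyl-(+)-catechin
Product: 3 3,5,7,3',4'-penta-O-benzyl-(+)-catechin
Conditions: NaH, BnBr, DMF, 0 °C to rt
Reagents that add atoms: benzyl bromide, BrCc1ccccc1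
Why: Williamson etherification of the secondary alkoxide formed with NaH; no stereocentre is involved.

Step 3
Reactants: 3 3,5,7,3',4'-penta-O-benzyl-(+)-catechin
Product: 4 8-bromo-3,5,7,3',4'-penta-O-benzyl-(+)-catechin
Conditions: NBS (1.0 equiv), CH2Cl2, −78 °C to rt
Reagents that add atoms: N-bromosuccinimide, O=C1CCC(=O)N1Br
Why: electrophilic aromatic bromination of the most electron-rich ring (ring A), at C8 (between O1 and the C7 ether) in preference to the more hindered C6, as is established for benzylated catechins.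

Step 4
Reactants: 4 8-bromo-3,5,7,3',4'-penta-O-benzyl-(+)-catechin
Product: 7 8-[(4,4,5,5-tetramethyl-1,3,2-dioxaborolan-2-yl)methyl]-3,5,7,3',4'-penta-O-benzyl-(+)-catechin, via aryllithium 5 (not isolated), via boron ate complex 6 (not isolated)
Conditions: n-BuLi, THF, −78 °C; then BrCH2Bpin, −78 °C to rt
Reagents that add atoms: 2-(bromomethyl)-4,4,5,5-tetramethyl-1,3,2-dioxaborolane, BrCB1OC(C)(C)C(C)(C)O1
Why: bromine–lithium exchange gives the C8 aryllithium, which adds to boron; 1,2-aryl shift with loss of bromide (Matteson homologation) should give the benzylic boronate.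

Step 5
Reactants: 8 3,5-bis(benzyloxy)phenol
Product: 10 2,6-bis(benzyloxy)-4-hydroxybenzaldehyde, via iminium chloride 9 (not isolated)
Conditions: POCl3, DMF, MeCN, 0 °C to rt; then H2O, rt
Reagents that add atoms: N,N-dimethylformamide, CN(C)C=O; water, O
Why: Vilsmeier–Haack formylation, expected mainly para to the free hydroxyl group (between the two benzyloxy groups) as with 3,5-dimethoxyphenol; the chelated ortho isomer is removed by chromatography and hydrolysis of 9 frees the aldehyde.

Step 6
Reactants: 10 2,6-bis(benzyloxy)-4-hydroxybenzaldehyde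
Product: 11 2,6-bis(benzyloxy)-4-hydroxy-3-iodobenzaldehyde
Conditions: NIS (1.0 equiv), TsOH·H2O (10 mol%), MeCN, 0 °C to rt
Reagents that add atoms: N-iodosuccinimide, O=C1CCC(=O)N1I
Why: electrophilic iodination ortho to the phenol; the para position is blocked and the two ortho positions are equivalent, so one equivalent of NIS should give a single mono-iodide.

Step 7
Reactants: 7 8-[(4,4,5,5-tetramethyl-1,3,2-dioxaborolan-2-yl)methyl]-3,5,7,3',4'-penta-O-benzyl-(+)-catechin; 11 2,6-bis(benzyloxy)-4-hydroxy-3-iodobenzaldehyde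
Product: 12 2,6-bis(benzyloxy)-4-hydroxy-3-[(penta-O-benzylcatechin-8-yl)methyl]benzaldehyde
Conditions: Pd(OAc)2 (5 mol%), SPhos (10 mol%), K3PO4, toluene–H2O, 80 °C
Reagents that add atoms: none
Why: Suzuki–Miyaura sp3–sp2 coupling of a primary benzylic boronate with an aryl iodide; the para formyl group helps oxidative addition, the bulky electron-rich phosphine copes with the two ortho substituents, and the free phenol and aldehyde are tolerated under aqueous phosphate.

Step 8
Reactants: 13 3,4-bis(benzyloxy)benzaldehyde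
Product: 14 1,2-bis(benzyloxy)-4-ethynylbenzene
Conditions: dimethyl (1-diazo-2-oxopropyl)phosphonate, K2CO3, MeOH–THF, rt
Reagents that add atoms: dimethyl (1-diazo-2-oxopropyl)phosphonate, COP(=O)(OC)C(=[N+]=[N-])C(C)=O
Why: Seyferth–Gilbert homologation with the Ohira–Bestmann reagent turns the aryl aldehyde into the terminal alkyne under mild base that leaves the benzyl ethers alone.

Step 9
Reactants: 14 1,2-bis(benzyloxy)-4-ethynylbenzene; 15 3,4,5-tris(benzyloxy)benzoic acid
Product: 16 (Z)-2-[3,4-bis(benzyloxy)phenyl]ethenyl 3,4,5-tris(benzyloxy)benzoate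
Conditions: Ru(η3-2-methylallyl)2(dppb) (2 mol%), toluene, 65 °C
Reagents that add atoms: none
Why: ruthenium-catalysed anti-Markovnikov addition of a carboxylic acid to a terminal alkyne; carboxylate attack on the ruthenium vinylidene and protonolysis give the (Z)-enol ester, as established for benzoic acids and arylacetylenes.

Step 10
Reactants: 12 2,6-bis(benzyloxy)-4-hydroxy-3-[(penta-O-benzylcatechin-8-yl)methyl]benzaldehyde; 16 (Z)-2-[3,4-bis(benzyloxy)phenyl]ethenyl 3,4,5-tris(benzyloxy)benzoate
Product: 18 perbenzylated 6-formyl-epicatechin-3-O-gallate-(4β→8)-catechin, via quinone methide 17 (not isolated)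
Conditions: divided cell, reticulated vitreous carbon anode, Pt cathode, 16 (3 equiv), 2,6-lutidine (4 equiv), LiClO4 (0.3 M), MeNO2–CH2Cl2, controlled potential at the first anodic wave of 12 with lutidine (found by cyclic voltammetry), 2.1 F/mol, 0 °C, then rt
Reagents that add atoms: none
Why: Proposed new method: the phenol of 12, hydrogen-bonded to 2,6-lutidine, is the most easily oxidised group, so the anode takes two electrons and the base takes the phenolic and the doubly benzylic proton to give quinone methide 17 (the para position is closed by the formyl group, so no para-quinone methide can form), and 17 then adds the electron-rich (Z)-styrenyl ester 16 in an inverse-demand hetero-Diels–Alder reaction. The closest known reactions are the anodic and Ag2O oxidations of ortho-alkylphenols to ortho-quinone methides and the [4+2] additions of such methides to styrenes; generation of an aryl-substituted methide by direct electrolysis of a 2-benzylphenol in the presence of an oxidisable styrene has not been shown. Ring C of unit M closes as a six-membered ring by intermolecular [4+2] cycloaddition, O1–C2 and C3–C4 forming on one face of the alkene, with C4 bonding to the acyloxy-bearing carbon because the dialkoxyaryl group stabilises the positive charge that builds at C2. C2 and C3 come out cis because the addition is suprafacial on the (Z)-alkene; C4 comes out trans to C3 when the L aryl group lies on the inner (carbonyl) side of the methide, which is expected here because the outer side is blocked by the peri C5 benzyloxy group, and the alkene adds endo, an arrangement that holds this aryl group anti to the C3 gallate. The step needs oxidation at the phenol only, secured by electrolysis at the first wave well below the potentials of the benzyl ethers and of 16, and needs no acid, secured by the lutidine buffer, so the benzhydryl C4–C8 bond is not ionised. The face of 17 that is attacked is differentiated only by the C2 and C3 centres of unit L, so the 4β isomer is expected together with the isomer of opposite configuration in unit M and is separated by chromatography.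

Step 11
Reactants: 18 perbenzylated 6-formyl-epicatechin-3-O-gallate-(4β→8)-catechin; 8 3,5-bis(benzyloxy)phenol; 16 (Z)-2-[3,4-bis(benzyloxy)phenyl]ethenyl 3,4,5-tris(benzyloxy)benzoate
Product: 21 perbenzylated trimer, via benzodioxaborin 19 (not isolated), via quinone methide 20 (not isolated)
Conditions: PhB(OH)2 (1.1 equiv), EtCO2H (20 mol%), 16 (3 equiv), toluene, 4 Å MS, 80 °C then 110 °C
Reagents that add atoms: none
Why: known three-component quinone methide chroman synthesis in which the boronic acid templates ortho-specific condensation of the phenol with the aldehyde to 19, which opens to methide 20 and adds the (Z)-styrenyl ester by hetero-Diels–Alder reaction, C2 and C3 of unit U cis from the alkene geometry and C4 trans by the same inner-aryl/endo arrangement as in step 10 (peri C5 benzyloxy group of ring A of U), while the face is set only by unit M so that the 4β isomer is separated from its diastereomer by chromatography.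

Step 12
Reactants: 21 perbenzylated trimer
Product: 22 CNP0112921.1
Conditions: H2 (1 atm), Pd(OH)2/C, THF–MeOH–H2O, rt
Reagents that add atoms: none
Why: hydrogenolysis of the nineteen benzyl ethers over Pearlman's catalyst under neutral conditions should leave the two gallate esters, the two interflavan bonds and the eight stereocentres unchanged.

**Compound list**
1 | (+)-catechin, (2R,3S) | O[C@H]1Cc2c(O)cc(O)cc2O[C@@H]1c1ccc(O)c(O)c1 | starting material
2 | 5,7,3',4'-tetra-O-benzyl-(+)-catechin | c7c(OCc9ccccc9)cc(OCc9ccccc9)c8c7O[C@H](c6ccc(OCc9ccccc9)c(OCc9ccccc9)c6)[C@@H](O)C8 | intermediate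
3 | 3,5,7,3',4'-penta-O-benzyl-(+)-catechin | c7c(OCc9ccccc9)cc(OCc9ccccc9)c8c7O[C@H](c6ccc(OCc9ccccc9)c(OCc9ccccc9)c6)[C@@H](OCc9ccccc9)C8 | intermediate
4 | 8-bromo-3,5,7,3',4'-penta-O-benzyl-(+)-catechin | Brc7c(OCc9ccccc9)cc(OCc9ccccc9)c8c7O[C@H](c6ccc(OCc9ccccc9)c(OCc9ccccc9)c6)[C@@H](OCc9ccccc9)C8 | intermediate
5 | 8-lithio-penta-O-benzylcatechin (formed in the flask) | [Li]c7c(OCc9ccccc9)cc(OCc9ccccc9)c8c7O[C@H](c6ccc(OCc9ccccc9)c(OCc9ccccc9)c6)[C@@H](OCc9ccccc9)C8 | intermediate
6 | lithium (bromomethyl)(penta-O-benzylcatechin-8-yl)(pinacolato)borate (formed in the flask) | [Li+].BrC[B-]1(OC(C)(C)C(C)(C)O1)c7c(OCc9ccccc9)cc(OCc9ccccc9)c8c7O[C@H](c6ccc(OCc9ccccc9)c(OCc9ccccc9)c6)[C@@H](OCc9ccccc9)C8 | intermediate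
7 | 8-[(4,4,5,5-tetramethyl-1,3,2-dioxaborolan-2-yl)methyl]-3,5,7,3',4'-penta-O-benzyl-(+)-catechin | CC1(C)OB(OC1(C)C)Cc7c(OCc9ccccc9)cc(OCc9ccccc9)c8c7O[C@H](c6ccc(OCc9ccccc9)c(OCc9ccccc9)c6)[C@@H](OCc9ccccc9)C8 | intermediate
8 | 3,5-bis(benzyloxy)phenol | Oc1cc(OCc2ccccc2)cc(OCc2ccccc2)c1 | starting material
9 | [2,6-bis(benzyloxy)-4-hydroxybenzylidene]dimethyliminium chloride (formed in the flask) | C[N+](C)=Cc1c(OCc2ccccc2)cc(O)cc1OCc1ccccc1.[Cl-] | intermediate
10 | 2,6-bis(benzyloxy)-4-hydroxybenzaldehyde | O=Cc1c(OCc2ccccc2)cc(O)cc1OCc1ccccc1 | intermediate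
11 | 2,6-bis(benzyloxy)-4-hydroxy-3-iodobenzaldehyde | O=Cc1c(OCc2ccccc2)cc(O)c(I)c1OCc1ccccc1 | intermediate
12 | 2,6-bis(benzyloxy)-4-hydroxy-3-[(penta-O-benzylcatechin-8-yl)methyl]benzaldehyde (key-step precursor) | O=Cc3c(OCc9ccccc9)cc(O)c(Cc7c(OCc9ccccc9)cc(OCc9ccccc9)c8c7O[C@H](c6ccc(OCc9ccccc9)c(OCc9ccccc9)c6)[C@@H](OCc9ccccc9)C8)c3OCc9ccccc9 | intermediate
13 | 3,4-bis(benzyloxy)benzaldehyde | O=Cc1ccc(OCc2ccccc2)c(OCc2ccccc2)c1 | starting material
14 | 1,2-bis(benzyloxy)-4-ethynylbenzene | C#Cc1ccc(OCc2ccccc2)c(OCc2ccccc2)c1 | intermediate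
15 | 3,4,5-tris(benzyloxy)benzoic acid | OC(=O)c1cc(OCc2ccccc2)c(OCc2ccccc2)c(OCc2ccccc2)c1 | starting material
16 | (Z)-2-[3,4-bis(benzyloxy)phenyl]ethenyl 3,4,5-tris(benzyloxy)benzoate | O=C(O/C=C\c1ccc(OCc9ccccc9)c(OCc9ccccc9)c1)c1cc(OCc9ccccc9)c(OCc9ccccc9)c(OCc9ccccc9)c1 | intermediate
17 | (Z)-ortho-quinone methide of 12: 2,4-bis(benzyloxy)-6-oxo-5-[(penta-O-benzylcatechin-8-yl)methylidene]cyclohexa-1,3-diene-1-carbaldehyde, L aryl group syn to the carbonyl (formed in the flask) | O=C1C=C(OCc9ccccc9)C(C=O)=C(OCc9ccccc9)/C1=C/c7c(OCc9ccccc9)cc(OCc9ccccc9)c8c7O[C@H](c6ccc(OCc9ccccc9)c(OCc9ccccc9)c6)[C@@H](OCc9ccccc9)C8 | intermediate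
18 | benzyl-protected dimer: unit M = 5,7,3',4'-tetra-O-benzyl-6-formyl-epicatechin 3-O-(3,4,5-tri-O-benzylgallate), 2,3-cis-3,4-trans (2R,3R,4R), C4 bonded (4β) to C8 of penta-O-benzylcatechin (key-step product) | O=Cc3c(OCc9ccccc9)cc4c(c3OCc9ccccc9)[C@H](c7c(OCc9ccccc9)cc(OCc9ccccc9)c8c7O[C@H](c6ccc(OCc9ccccc9)c(OCc9ccccc9)c6)[C@@H](OCc9ccccc9)C8)[C@@H](OC(=O)c5cc(OCc9ccccc9)c(OCc9ccccc9)c(OCc9ccccc9)c5)[C@@H](c6ccc(OCc9ccccc9)c(OCc9ccccc9)c6)O4 | intermediate
19 | 5,7-bis(benzyloxy)-2-phenyl-4H-1,3,2-benzodioxaborin carrying at C4 the C6 aryl group of unit M of 18, both C4 epimers (formed in the flask) | c1ccccc1B1Oc2cc(OCc9ccccc9)cc(OCc9ccccc9)c2C(O1)c3c(OCc9ccccc9)cc4c(c3OCc9ccccc9)[C@H](c7c(OCc9ccccc9)cc(OCc9ccccc9)c8c7O[C@H](c6ccc(OCc9ccccc9)c(OCc9ccccc9)c6)[C@@H](OCc9ccccc9)C8)[C@@H](OC(=O)c5cc(OCc9ccccc9)c(OCc9ccccc9)c(OCc9ccccc9)c5)[C@@H](c6ccc(OCc9ccccc9)c(OCc9ccccc9)c6)O4 | intermediate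
20 | (Z)-ortho-quinone methide of unit U: 3,5-bis(benzyloxy)-6-(arylmethylidene)cyclohexa-2,4-dien-1-one, aryl = C6 of unit M, syn to the carbonyl (formed in the flask) | O=C1C=C(OCc9ccccc9)C=C(OCc9ccccc9)/C1=C/c3c(OCc9ccccc9)cc4c(c3OCc9ccccc9)[C@H](c7c(OCc9ccccc9)cc(OCc9ccccc9)c8c7O[C@H](c6ccc(OCc9ccccc9)c(OCc9ccccc9)c6)[C@@H](OCc9ccccc9)C8)[C@@H](OC(=O)c5cc(OCc9ccccc9)c(OCc9ccccc9)c(OCc9ccccc9)c5)[C@@H](c6ccc(OCc9ccccc9)c(OCc9ccccc9)c6)O4 | intermediate
21 | benzyl-protected trimer (nineteen benzyl ethers): unit U = 5,7,3',4'-tetra-O-benzyl-epicatechin 3-O-(tri-O-benzylgallate), 2,3-cis-3,4-trans, C4 bonded (4β) to C6 of unit M | O=C(O[C@@H]1[C@@H](c3c(OCc9ccccc9)cc4c(c3OCc9ccccc9)[C@H](c7c(OCc9ccccc9)cc(OCc9ccccc9)c8c7O[C@H](c6ccc(OCc9ccccc9)c(OCc9ccccc9)c6)[C@@H](OCc9ccccc9)C8)[C@@H](OC(=O)c5cc(OCc9ccccc9)c(OCc9ccccc9)c(OCc9ccccc9)c5)[C@@H](c6ccc(OCc9ccccc9)c(OCc9ccccc9)c6)O4)c2c(OCc9ccccc9)cc(OCc9ccccc9)cc2O[C@@H]1c1ccc(OCc9ccccc9)c(OCc9ccccc9)c1)c1cc(OCc9ccccc9)c(OCc9ccccc9)c(OCc9ccccc9)c1 | intermediate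
22 | CNP0112921.1 | O=C(O[C@@H]1[C@@H](c2c(O)cc3c(c2O)[C@H](c2c(O)cc(O)c4c2O[C@H](c2ccc(O)c(O)c2)[C@@H](O)C4)[C@@H](OC(=O)c2cc(O)c(O)c(O)c2)[C@@H](c2ccc(O)c(O)c2)O3)c2c(O)cc(O)cc2O[C@@H]1c1ccc(O)c(O)c1)c1cc(O)c(O)c(O)c1 | target

**Step count**
Total: 12 steps. Longest linear sequence: 8 steps (steps 1, 2, 3, 4, 7, 10, 11, 12).

**Steps most likely to fail**

Step 10 (Proposed new method). The oxidation may not stay at the phenol: phenoxyl radicals may couple through the free C8 position of ring A of M, or the styrenyl ester may be co-oxidised. The cycloaddition may also show poor endo and facial selectivity; an outer-aryl methide reacting endo would give the 4α isomer. The fallback sets out from 12 and comes back at 18, and takes oxidation and cycloaddition apart. Compound 12 is treated with DDQ (1.0 equiv) in CH2Cl2–MeOH at 0 °C. Hydride abstraction from the doubly benzylic CH2 and capture by methanol should give the ortho-hydroxybenzhydryl methyl ether F1 (both epimers), a known benzylic oxidation of electron-rich diarylmethanes. Isolated F1 and 16 are then stirred with a chiral BINOL-derived phosphoric acid (10 mol%) and 5 Å molecular sieves in toluene at room temperature. This is the known Brønsted acid-catalysed generation of a hydrogen-bonded ortho-quinone methide from an ortho-hydroxybenzyl ether and its [4+2] addition to a styrene. It should give 18, with the catalyst enantiomer chosen to favour the 4β face.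

Step 11. The hindered aldehyde may condense slowly, 16 may be lost thermally at 110 °C, and methide 20 may add without facial preference. The fallback sets out from 18 and 8 and comes back at 21. Benzodioxaborin 19 is formed as in step 11 but at 80 °C and without the alkene. Its boron is removed by exchange with diethanolamine, which should give the ortho-hydroxybenzhydrol F2. F2 and 16 are then combined with a chiral phosphoric acid (10 mol%) and 4 Å sieves in toluene at 0 °C to room temperature. This is the known acid-catalysed dehydration of ortho-hydroxybenzhydrols to hydrogen-bonded quinone methides and their asymmetric [4+2] addition to styrenes, so the face is set by the catalyst and not by unit M.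

Step 7. The electron-rich benzylic boronate may protodeboronate, and transmetalation at the doubly ortho-substituted arylpalladium centre may be slow. The fallback sets out from 10 and 3 and comes back at 12. Compound 10 is aminomethylated ortho to the phenol with dimethyl(methylidene)ammonium iodide in CH2Cl2 (Mannich reaction) to the benzylamine F3. F3 is heated with 3 (2 equiv) in toluene–acetic acid at 90 °C. Loss of dimethylamine gives the ortho-quinone methide of the aldehyde ring, which alkylates C8 of 3, the position also taken by bromine in step 3. This is a Friedel–Crafts alkylation by a phenolic Mannich base, known for phloroglucinol ethers. A C6-linked isomer, if formed, is removed by chromatography.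

**Further compounds**
F1 | step 10 | 2,6-bis(benzyloxy)-4-hydroxy-3-[methoxy(penta-O-benzylcatechin-8-yl)methyl]benzaldehyde, both epimers at the methoxy carbon | O=Cc3c(OCc9ccccc9)cc(O)c(C(OC)c7c(OCc9ccccc9)cc(OCc9ccccc9)c8c7O[C@H](c6ccc(OCc9ccccc9)c(OCc9ccccc9)c6)[C@@H](OCc9ccccc9)C8)c3OCc9ccccc9
F2 | step 11 | ortho-hydroxybenzhydrol from 18 and 8: [2,4-bis(benzyloxy)-6-hydroxyphenyl](C6 aryl group of unit M of 18)methanol, both carbinol epimers | Oc1cc(OCc9ccccc9)cc(OCc9ccccc9)c1C(O)c3c(OCc9ccccc9)cc4c(c3OCc9ccccc9)[C@H](c7c(OCc9ccccc9)cc(OCc9ccccc9)c8c7O[C@H](c6ccc(OCc9ccccc9)c(OCc9ccccc9)c6)[C@@H](OCc9ccccc9)C8)[C@@H](OC(=O)c5cc(OCc9ccccc9)c(OCc9ccccc9)c(OCc9ccccc9)c5)[C@@H](c6ccc(OCc9ccccc9)c(OCc9ccccc9)c6)O4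
F3 | step 7 | 2,6-bis(benzyloxy)-3-[(dimethylamino)methyl]-4-hydroxybenzaldehyde | O=Cc1c(OCc2ccccc2)cc(O)c(CN(C)C)c1OCc1ccccc1
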